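**Strategy.** Ring C is cut at C3–C4. The C4 carbonyl carbon and the oxygen-bearing benzylic C2 sit in a 1,3-relationship, so C4 is made nucleophilic as a lithiated 2-aryl-1,3-dithiane on ring A, while C3 and C2 arrive together as (S)-styrene oxide. In one operation the key step forges C3–C4 and places the C2 carbinol with the epoxide's configuration intact; Mitsunobu closure of the O1–C2 bond later inverts it to 2S. The precursor is the bis-MOM-protected 3,5-diprenylaryl dithiane, built from 2,4,6-tribromoresorcinol by three bromine–lithium exchanges, the last delivering the dithiane ring without acid.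

Key step: step 5

Assumption: the target is the (2S)-enantiomer; (S)-styrene oxide gives the (R)-carbinol with unchanged geometry (the descriptor changes only through CIP priorities), and one inversion then gives 2S.
Assumption: aryl MOM ethers do not survive Lewis acid/dithiol mixtures, so the dithiane is attached as an electrophile to an aryl Grignard rather than made from an aldehyde after protection; both phenols carry MOM because ring C can close only on the phenol ortho to the dithiane.
Assumption: 2,4,6-tribromoresorcinol, prenyl bromide, 1,3-dithiane and (S)-styrene oxide are bought.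

Step 1
Reactants: 1 2,4,6-tribromoresorcinol (2,4,6-tribromobenzene-1,3-diol)
Product: 2 1,3,5-tribromo-2,4-bis(methoxymethoxy)benzene
Conditions: NaH, MOMCl, DMF, 0 °C → rt
Reagents that add atoms: chloromethyl methyl ether (MOMCl), COCCl
Why: Williamson-type O-alkylation of the two acidic, bromine-flanked phenoxides with the highly reactive α-chloro ether should give the bis-MOM ether, whose oxygens later stabilise the ortho organometallics.

Step 2
Reactants: 2 1,3,5-tribromo-2,4-bis(methoxymethoxy)benzene, 3 prenyl bromide (1-bromo-3-methylbut-2-ene)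
Product: 5 1,5-dibromo-2,4-bis(methoxymethoxy)-3-(3-methylbut-2-enyl)benzene, via aryllithium 4 (not isolated)
Conditions: n-BuLi (1.0 equiv), THF, −78 °C; then CuI (10 mol%), 3, −78 °C → rt
Reagents that add atoms: none
Why: Bromine–lithium exchange at −78 °C outruns every deprotonation and should settle on the bromine flanked by both MOM ethers, whose aryllithium is held by two chelating ortho oxygens, after which copper-catalysed SN2 allylation installs the first prenyl group between the two oxygens; if some exchange occurred at a lateral bromine instead, step 3 would converge on the same compound 7.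

Step 3
Reactants: 5 1,5-dibromo-2,4-bis(methoxymethoxy)-3-(3-methylbut-2-enyl)benzene, 3 prenyl bromide
Product: 7 1-bromo-2,4-bis(methoxymethoxy)-3,5-bis(3-methylbut-2-enyl)benzene, via aryllithium 6 (not isolated)
Conditions: n-BuLi (1.0 equiv), THF, −78 °C; then CuI (10 mol%), 3, −78 °C → rt
Reagents that add atoms: none
Why: The same bromine–lithium exchange and copper-catalysed allylation is repeated on a substrate whose two bromines are equivalent by symmetry, so one equivalent of n-BuLi should give a single aryllithium, formed faster than the benzylic–allylic CH2 of the first prenyl group can be deprotonated.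

Step 4
Reactants: 7 1-bromo-2,4-bis(methoxymethoxy)-3,5-bis(3-methylbut-2-enyl)benzene, 8 1,3-dithiane
Product: 12 2-[2,4-bis(methoxymethoxy)-3,5-bis(3-methylbut-2-enyl)phenyl]-1,3-dithiane, via aryllithium 9 (not isolated), via aryl Grignard 10 (not isolated), via 2-chloro-1,3-dithiane 11 (not isolated)
Conditions: n-BuLi, THF, −78 °C; MgBr2·OEt2, −78 → 0 °C; then 11 (made beforehand from 8 with NCS, benzene, rt, filtered solution), 0 °C → rt
Reagents that add atoms: none
Why: After a third bromine–lithium exchange and transmetalation to the less basic aryl Grignard, nucleophilic substitution at C2 of 2-chloro-1,3-dithiane (an α-chloro sulfide reacting through the sulfur-stabilised dithienium ion, a known route from Grignard reagents to 2-substituted dithianes) should attach the intact dithiane ring under acid-free conditions that leave the MOM ethers and prenyl groups untouched.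

Step 5
Reactants: 12 2-[2,4-bis(methoxymethoxy)-3,5-bis(3-methylbut-2-enyl)phenyl]-1,3-dithiane, 13 (S)-styrene oxide [(2S)-2-phenyloxirane]
Product: 15 (1R)-2-{2-[2,4-bis(methoxymethoxy)-3,5-bis(3-methylbut-2-enyl)phenyl]-1,3-dithian-2-yl}-1-phenylethan-1-ol, via lithiated dithiane 14 (not isolated)
Conditions: n-BuLi (1.05 equiv), THF, −78 → −20 °C; then 13, −20 °C → rt; H2O quench
Reagents that add atoms: none
Why: Deprotonation of the doubly sulfur-stabilised benzylic C–H by n-BuLi, with lithium held by the neighbouring MOM oxygen, should give carbanion 14, which displaces the epoxide oxygen from the CH2 terminus in an SN2 ring opening and so forges C3–C4. The closest known reaction type is the Corey–Seebach alkylation of 2-aryl-2-lithio-1,3-dithianes with terminal epoxides. No ring is closed; the oxirane is opened. No stereocentre is created: the future C2 keeps all four of its bonds, so the (S)-epoxide passes its geometry on unchanged, and the descriptor becomes R only because CH2 and phenyl swap CIP rank. The step needs regioselectivity for the terminal over the benzylic epoxide carbon, which the bulk of the fully substituted carbanion and the absence of any strong Lewis acid should secure. It also needs chemoselective deprotonation, which the far higher acidity of the dithiane C–H compared with the prenyl CH2 groups should secure.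

Step 6
Reactants: 15 (1R)-2-{2-[2,4-bis(methoxymethoxy)-3,5-bis(3-methylbut-2-enyl)phenyl]-1,3-dithian-2-yl}-1-phenylethan-1-ol
Product: 16 4-{2-[(2R)-2-hydroxy-2-phenylethyl]-1,3-dithian-2-yl}-2,6-bis(3-methylbut-2-enyl)benzene-1,3-diol
Conditions: HCl (3 M aq), MeOH, rt → 40 °C
Reagents that add atoms: none
Why: Acid-catalysed acetal exchange with methanol should release both phenols as dimethoxymethane is lost, under the mild conditions customary for MOM removal from prenylated phenols, which the dithiane, the non-activated benzylic alcohol and the prenyl groups should tolerate.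

Step 7
Reactants: 16 4-{2-[(2R)-2-hydroxy-2-phenylethyl]-1,3-dithian-2-yl}-2,6-bis(3-methylbut-2-enyl)benzene-1,3-diol
Product: 17 (2S)-6,8-bis(3-methylbut-2-enyl)-2-phenyl-2,3-dihydrospiro[chromene-4,2'-[1,3]dithian]-7-ol
Conditions: PPh3, DIAD, THF (0.02 M), 0 °C → rt
Reagents that add atoms: none
Why: In this Mitsunobu etherification the alkoxyphosphonium ion of the secondary alcohol should be displaced intramolecularly (6-exo-tet SN2) by the only phenoxide within reach, the one ortho to the dithiane, with inversion from R to 2S, while the dithiane keeps C4 non-enolisable so that no E1cB dehydration to a chalcone can compete.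

Step 8
Reactants: 17 (2S)-6,8-bis(3-methylbut-2-enyl)-2-phenyl-2,3-dihydrospiro[chromene-4,2'-[1,3]dithian]-7-ol
Product: 18 (2S)-7-hydroxy-6,8-bis(3-methylbut-2-enyl)-2-phenyl-2,3-dihydro-4H-chromen-4-one (7-hydroxy-6,8-diprenylflavanone)
Conditions: MeI (excess), CaCO3, MeCN/H2O (4:1), 45 °C
Reagents that add atoms: water, O
Why: Alkylative hydrolysis of the dithioketal (S-methylation, ionisation to a cation stabilised by the para-hydroxy and ortho-alkoxy ring, capture by water) should unveil the C4 ketone in a non-oxidising, near-neutral medium that spares the prenyl alkenes, the free phenol and the base-sensitive C2 stereocentre.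

**Compound list**

1 | 2,4,6-tribromoresorcinol (2,4,6-tribromobenzene-1,3-diol) | Oc1c(Br)cc(Br)c(O)c1Br | starting material
2 | 1,3,5-tribromo-2,4-bis(methoxymethoxy)benzene | COCOc1c(Br)cc(Br)c(OCOC)c1Br | intermediate
3 | prenyl bromide (1-bromo-3-methylbut-2-ene) | CC(C)=CCBr | starting material
4 | [3,5-dibromo-2,6-bis(methoxymethoxy)phenyl]lithium | [Li]c1c(OCOC)c(Br)cc(Br)c1OCOC | intermediate
5 | 1,5-dibromo-2,4-bis(methoxymethoxy)-3-(3-methylbut-2-enyl)benzene | COCOc1c(Br)cc(Br)c(OCOC)c1CC=C(C)C | intermediate
6 | [5-bromo-2,4-bis(methoxymethoxy)-3-(3-methylbut-2-enyl)phenyl]lithium | COCOc1c([Li])cc(Br)c(OCOC)c1CC=C(C)C | intermediate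
7 | 1-bromo-2,4-bis(methoxymethoxy)-3,5-bis(3-methylbut-2-enyl)benzene | COCOc1c(CC=C(C)C)cc(Br)c(OCOC)c1CC=C(C)C | intermediate
8 | 1,3-dithiane | C1CSCSC1 | starting material
9 | [2,4-bis(methoxymethoxy)-3,5-bis(3-methylbut-2-enyl)phenyl]lithium | COCOc1c(CC=C(C)C)cc([Li])c(OCOC)c1CC=C(C)C | intermediate
10 | [2,4-bis(methoxymethoxy)-3,5-bis(3-methylbut-2-enyl)phenyl]magnesium bromide | COCOc1c(CC=C(C)C)cc([Mg]Br)c(OCOC)c1CC=C(C)C | intermediate
11 | 2-chloro-1,3-dithiane | ClC1SCCCS1 | intermediate
12 | 2-[2,4-bis(methoxymethoxy)-3,5-bis(3-methylbut-2-enyl)phenyl]-1,3-dithiane | COCOc1c(CC=C(C)C)cc(C2SCCCS2)c(OCOC)c1CC=C(C)C | intermediate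
13 | (S)-styrene oxide [(2S)-2-phenyloxirane] | O1[C@@H](c2ccccc2)C1 | starting material
14 | {2-[2,4-bis(methoxymethoxy)-3,5-bis(3-methylbut-2-enyl)phenyl]-1,3-dithian-2-yl}lithium | COCOc1c(CC=C(C)C)cc(C2([Li])SCCCS2)c(OCOC)c1CC=C(C)C | intermediate
15 | (1R)-2-{2-[2,4-bis(methoxymethoxy)-3,5-bis(3-methylbut-2-enyl)phenyl]-1,3-dithian-2-yl}-1-phenylethan-1-ol | COCOc1c(CC=C(C)C)cc(C2(C[C@@H](O)c3ccccc3)SCCCS2)c(OCOC)c1CC=C(C)C | intermediate
16 | 4-{2-[(2R)-2-hydroxy-2-phenylethyl]-1,3-dithian-2-yl}-2,6-bis(3-methylbut-2-enyl)benzene-1,3-diol | Oc1c(CC=C(C)C)cc(C2(C[C@@H](O)c3ccccc3)SCCCS2)c(O)c1CC=C(C)C | intermediate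
17 | (2S)-6,8-bis(3-methylbut-2-enyl)-2-phenyl-2,3-dihydrospiro[chromene-4,2'-[1,3]dithian]-7-ol | CC(C)=CCc1cc2c(c(CC=C(C)C)c1O)O[C@H](c1ccccc1)CC21SCCCS1 | intermediate
18 | (2S)-7-hydroxy-6,8-bis(3-methylbut-2-enyl)-2-phenyl-2,3-dihydro-4H-chromen-4-one (7-hydroxy-6,8-diprenylflavanone) | CC(C)=CCc1cc2c(c(CC=C(C)C)c1O)O[C@H](c1ccccc1)CC2=O | target

**Step count and risk**

Total step count: 8. Longest linear sequence: 8 steps (1 → 18).

Steps most likely to fail:

Step 5 (key step). What may go wrong: slow or misdirected ring opening. The hindered, delocalised carbanion may attack the benzylic epoxide carbon in part, or act as a base and isomerise the epoxide, so that conversion or regioselectivity falls short. Fallback: set the stereocentre by catalyst-controlled ketone reduction instead of carrying it in from the epoxide. It sets out from aryl bromide 7 and comes back at carbinol 15. Copper-free Sonogashira coupling of 7 with racemic 1-phenylprop-2-yn-1-ol (PdCl2(MeCN)2, XPhos, i.e. 2-dicyclohexylphosphino-2',4',6'-triisopropylbiphenyl, Cs2CO3, MeCN, 80 °C) should give the propargylic alcohol 3-[2,4-bis(methoxymethoxy)-3,5-bis(3-methylbut-2-enyl)phenyl]-1-phenylprop-2-yn-1-ol F1. Oxidation with MnO2 in CH2Cl2 should give the ynone 3-[2,4-bis(methoxymethoxy)-3,5-bis(3-methylbut-2-enyl)phenyl]-1-phenylprop-2-yn-1-one F2. Double conjugate addition of propane-1,3-dithiol (NaOMe, MeOH/CH2Cl2, −10 °C → rt) should place both sulfur atoms on the aryl-bearing alkyne carbon and give the β-keto dithiane 2-{2-[2,4-bis(methoxymethoxy)-3,5-bis(3-methylbut-2-enyl)phenyl]-1,3-dithian-2-yl}-1-phenylethan-1-one F3. Corey–Bakshi–Shibata reduction with (S)-2-methyl-CBS-oxazaborolidine [(3aS)-1-methyl-3,3-diphenyltetrahydro-1H,3H-pyrrolo[1,2-c][1,3,2]oxazaborole] and BH3·SMe2 in THF at −20 °C should then give 15, phenyl acting as the large group as in acetophenone. The enantiomeric purity would then rest on this reduction.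

Step 4. What may go wrong: loss of the aryl Grignard by proton or chlorine abstraction from the labile 2-chloro-1,3-dithiane instead of C–C bond formation. Fallback: classical thioacetalisation of an aldehyde, with the protecting groups put on afterwards. It sets out from aryllithium 9 and comes back at dithiane 12. Quenching 9 with DMF should give 2,4-bis(methoxymethoxy)-3,5-bis(3-methylbut-2-enyl)benzaldehyde F4. Propane-1,3-dithiol with BF3·OEt2 in CH2Cl2 at −20 °C should form the dithiane while stripping both MOM groups, giving 4-(1,3-dithian-2-yl)-2,6-bis(3-methylbut-2-enyl)benzene-1,3-diol F5; the reaction is kept cold and short to spare the ortho-prenyl phenols. NaH and MOMCl in DMF at 0 °C should then restore the MOM ethers and give 12.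

Step 8. What may go wrong: incomplete S-alkylative cleavage of the dithioketal or competing O-methylation of the free phenol, while more forceful oxidative reagents are ruled out by the free ortho-prenyl phenol. Fallback: mask the phenol so that an oxidative unmasking becomes possible. It sets out from 17 and comes back at 18. Ac2O, pyridine and DMAP should give (2S)-6,8-bis(3-methylbut-2-enyl)-2-phenyl-2,3-dihydrospiro[chromene-4,2'-[1,3]dithian]-7-yl acetate F6. Dess–Martin periodinane in wet MeCN/CH2Cl2 should cleave the dithioketal to (2S)-6,8-bis(3-methylbut-2-enyl)-4-oxo-2-phenyl-3,4-dihydro-2H-chromen-7-yl acetate F7. NH4OAc in aqueous MeOH at rt should remove the aryl acetate under neutral conditions that do not open ring C, giving 18.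

**Further compounds**

F1 | step 5 | 3-[2,4-bis(methoxymethoxy)-3,5-bis(3-methylbut-2-enyl)phenyl]-1-phenylprop-2-yn-1-ol (racemic) | COCOc1c(CC=C(C)C)cc(C#CC(O)c2ccccc2)c(OCOC)c1CC=C(C)C
F2 | step 5 | 3-[2,4-bis(methoxymethoxy)-3,5-bis(3-methylbut-2-enyl)phenyl]-1-phenylprop-2-yn-1-one | COCOc1c(CC=C(C)C)cc(C#CC(=O)c2ccccc2)c(OCOC)c1CC=C(C)C
F3 | step 5 | 2-{2-[2,4-bis(methoxymethoxy)-3,5-bis(3-methylbut-2-enyl)phenyl]-1,3-dithian-2-yl}-1-phenylethan-1-one | COCOc1c(CC=C(C)C)cc(C2(CC(=O)c3ccccc3)SCCCS2)c(OCOC)c1CC=C(C)C
F4 | step 4 | 2,4-bis(methoxymethoxy)-3,5-bis(3-methylbut-2-enyl)benzaldehyde | COCOc1c(CC=C(C)C)cc(C=O)c(OCOC)c1CC=C(C)C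
F5 | step 4 | 4-(1,3-dithian-2-yl)-2,6-bis(3-methylbut-2-enyl)benzene-1,3-diol | Oc1c(CC=C(C)C)cc(C2SCCCS2)c(O)c1CC=C(C)C
F6 | step 8 | (2S)-6,8-bis(3-methylbut-2-enyl)-2-phenyl-2,3-dihydrospiro[chromene-4,2'-[1,3]dithian]-7-yl acetate | CC(C)=CCc1cc2c(c(CC=C(C)C)c1OC(C)=O)O[C@H](c1ccccc1)CC21SCCCS1
F7 | step 8 | (2S)-6,8-bis(3-methylbut-2-enyl)-4-oxo-2-phenyl-3,4-dihydro-2H-chromen-7-yl acetate | CC(C)=CCc1cc2c(c(CC=C(C)C)c1OC(C)=O)O[C@H](c1ccccc1)CC2=O
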